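**Assumption:** The target has no stereocentre and no configurationally stable axis (the diaryl ether rotates freely), so the SMILES defines one achiral compound and no stereocontrol is needed.

## Structural features

The target, 2,3,5-tribromo-6-(2,4-dibromophenoxy)phenol, consists of two benzene rings joined only by an ether oxygen between C6 of ring A (C1 OH, C2 Br, C3 Br, C4 H, C5 Br) and C1' of ring B (C2' Br, C4' Br). There is no stereocentre, so all the difficulty is positional. The ether oxygen is flanked by three ortho substituents (C1–OH, C5–Br, C2'–Br) and both of its carbons are electron-poor, which makes an intermolecular C–O coupling slow. The five C–Br bonds are fragile towards low-valent Pd or Ni, hot copper, organolithium reagents (exchange, halogen migration, aryne formation) and hydrogenolysis, and the free C1–OH can close onto C2' to a dibenzo-p-dioxin under base and heat. Seen from the ether oxygen both rings carry bromine ortho and para (C5, C3; C2', C4'), but ring A also has C2–Br ortho to the hydroxyl and an unsubstituted C4 para to it, a pattern that bromination of a free 2-aryloxyphenol does not give. The real difficulty is therefore to form the crowded C6–O–C1' bond and to place an oxygen on C1 with full positional control while five bromines are present. The key step exploits the adjacency of C1 and C6: in the ring A fragment that carries its ether oxygen on C6, C1 is the only ortho or para carbon still bearing hydrogen, so an iodine(III) atom placed there holds ring B within reach of that oxygen, hands C1' over through a five-membered transition state and stays on C1 as the precursor of the hydroxyl group.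

## Logic of the disconnections

**11 to 8.** The C1–O bond of the hydroxyl group is cut and replaced by C1–I. Iodine is the one halogen that can be exchanged for a metal in the presence of five C–Br bonds, so the phenol never needs a protecting group and the ortho-dioxygenation problem becomes an ortho-iodo diaryl ether. The forward step must turn C–I into C–O chemoselectively (through 9 and 10) and stay cold enough that the metal next to C2–Br is not lost as an aryne.

**8 to 7 (key).** The ether bond O–C1' is cut while C1' is reconnected to the iodine on C1, a retro 1,4-aryl shift. In one sentence, the route is a thermal iodine-to-oxygen shift of ring B within an iodonium phenolate assembled by C–H iodonation of a tribromophenol. The hardest bond of the target thus becomes an intramolecular bond through a five-membered transition state, and the same iodine atom that carries ring B remains as the handle for the C1 oxygen. The forward step demands that only ring B migrates, that the shift outruns intermolecular arylation, and that the phenolate is not simply oxidised.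

**7 to 4 + 6.** The C1–I bond is cut, which separates the molecule into a ring A phenol and a ring B iodine(III) reagent; all five bromines are already in place in these two halves. The forward C–H iodonation must hit C1 only. This is guaranteed by the substitution of 4, where the other ortho and the para carbon carry bromine.

**6 to 5.** The two I–O bonds are cut, leading back to a purchasable iodoarene. The forward oxidation must stop at iodine(III).

**4 to 1.** The C–O bond of the phenol is cut via C–B (3) and C–Li (2) back to C–Br. Because all four C–Br bonds of 1 are equivalent by symmetry, a single exchange can give only one product and the 2,4,5-tribromo pattern is bought, not made. The forward step needs exactly one exchange and a temperature at which 2 does not lose lithium bromide.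

## Other disconnections considered

**Alternative 1:** The first idea is to cut the ether bond intermolecularly: Ullmann or iodonium O-arylation of 3,4,6-tribromo-2-methoxyphenol A1 with a 2,4-dibromophenyl donor to give the methyl ether A2, then Lewis-acid demethylation to 11. The chosen plan is preferred for three reasons.
- A1 cannot be made by brominating its unbrominated parent, because the third bromine would enter para to the methoxy group and not at C3, so A1 needs a multistep synthesis of its own.
- The coupling joins a di-ortho-substituted, weakly nucleophilic phenol with an ortho-substituted donor. Under copper, seven C–Br bonds compete; with a symmetric iodonium salt, one aryl group is lost.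
- A deprotection step is added at the end.

**Alternative 2:** A biomimetic cut of the same C6–O bond as a dehydrogenative coupling: anodic (or chemical one-electron) cross-coupling of 2,4-dibromophenol A3 with 2,3,5-tribromophenol A4, giving 11 in one step. The mechanism argues against it. A3 is the more easily oxidised partner and should mainly couple with itself. The radical from A4 has an unsubstituted para carbon, so C–O coupling there would give the para-linked isomer A5 alongside the ortho product. A4 itself is not a standard building block. The step count is attractive, but there is no element that enforces the one regiochemistry needed, whereas the chosen key step has a single possible outcome.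

**Alternative 3:** Cut the C–Br bonds instead and buy the diaryl ether: 2-phenoxyphenyl acetate A6, fourfold bromination directed by the ether oxygen to A7, ester cleavage to 3,5-dibromo-2-(2,4-dibromophenoxy)phenol A8 and a fifth bromination to 11. No C–O bond has to be made, but the regiochemistry rests on two uncertain competitions. The second bromination of ring A, ortho to the ether oxygen on an already deactivated ring, must beat over-bromination of ring B at C6'. The last bromine must enter ortho to the free hydroxyl (C2) and not para (C4). In the chosen plan every bromine position comes from a starting material.

Key step: step 3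

## Route

**Step 1**
Reactants: 1 1,2,4,5-tetrabromobenzene
Product: 4 2,4,5-tribromophenol, via (2,4,5-tribromophenyl)lithium 2 (not isolated), via dimethyl (2,4,5-tribromophenyl)boronate 3 (not isolated)
Conditions: n-BuLi (1.0 equiv), THF/Et2O, −78 °C; B(OMe)3, −78 °C → rt; AcOH, 30% H2O2, 0 °C → rt
Reagents that add atoms: hydrogen peroxide, OO
Why: Bromine–lithium exchange is fast at −78 °C and, since the four C–Br bonds of 1 are symmetry-equivalent, one exchange can give only 2; borylation to 3 and peroxide oxidation (1,2-shift of aryl from boron to oxygen) give 4 without touching the remaining C–Br bonds.

**Step 2**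
Reactants: 5 2,4-dibromo-1-iodobenzene
Product: 6 2,4-dibromo-1-(diacetoxyiodo)benzene
Conditions: AcOOH (35% in AcOH), 40 °C
Reagents that add atoms: peracetic acid, CC(=O)OO; acetic acid, CC(=O)O
Why: Standard oxidation of an iodoarene to its (diacetoxyiodo)arene with peracetic acid in acetic acid; the C–Br bonds are inert to the peracid, the ortho bromine only slows the oxidation, and water is the only by-product.

**Step 3**
Reactants: 4 2,4,5-tribromophenol; 6 2,4-dibromo-1-(diacetoxyiodo)benzene
Product: 8 1,2,5-tribromo-4-(2,4-dibromophenoxy)-3-iodobenzene, via 3,4,6-tribromo-2-[(2,4-dibromophenyl)iodonio]phenolate 7 (not isolated)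
Conditions: K2CO3 (2.2 equiv), MeCN, 0 °C → rt; then dilute (0.02 M), 80 °C
Reagents that add atoms: none
Why: The phenolate of 4 displaces acetate on iodine(III) of 6 and the aryl-λ3-iodanyl group is transferred to the one unsubstituted carbon ortho to the oxygen, and loss of the second acetate gives the iodonium phenolate 7, the known route to aryliodonium phenolates from acidic phenols. On warming, the phenolate oxygen attacks the iodine-bound carbon C1' of ring B through a five-membered spiro transition state (O–C6–C1–I–C1'), iodine(III) leaves as the aryl iodide function on C1 and the diaryl ether bond results, a 1,4 aryl shift from iodine to oxygen of the Smiles type. The closest known reaction type is the thermal rearrangement of iodonium ylides of phenols and of 1,3-dicarbonyl compounds to ortho-iodo aryl ethers. No ring is closed and no stereocentre is formed. Site selectivity of the iodonation is secured by the substrate, because the other ortho and the para carbon of 4 carry bromine and the remaining C–H is meta to oxygen and flanked by two bromines. Only ring B can migrate, because ring A is the tether, so no aryl group is wasted and no transfer selectivity arises, and the ortho and para bromines of ring B stabilise the negative charge building up at the ipso carbon while the ortho bromine adds the steric acceleration known for iodonium arylations. The three bromines make the phenolate hard to oxidise to a phenoxenium ion, which should favour C–I bond formation over dearomatisation, as with nitrophenols. Dilution before heating keeps the shift intramolecular.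

**Step 4**
Reactants: 8 1,2,5-tribromo-4-(2,4-dibromophenoxy)-3-iodobenzene
Product: 11 2,3,5-tribromo-6-(2,4-dibromophenoxy)phenol, via [2,3,5-tribromo-6-(2,4-dibromophenoxy)phenyl]magnesium chloride 9 (not isolated), via dimethyl [2,3,5-tribromo-6-(2,4-dibromophenoxy)phenyl]boronate 10 (not isolated)
Conditions: i-PrMgCl·LiCl (1.05 equiv), THF, −78 °C; B(OMe)3, −78 → 0 °C; AcOH, 30% H2O2, 0 °C → rt
Reagents that add atoms: hydrogen peroxide, OO
Why: Iodine–magnesium exchange is far faster at C–I than at C–Br and the carbanion is stabilised by the flanking oxygen and bromine, while at −78 °C the ortho-bromo arylmagnesium 9 should not eliminate to an aryne; borylation to 10 and acidic peroxide oxidation (boron-to-oxygen 1,2-aryl shift) place the hydroxyl exactly where the iodine was, and the acidic medium avoids protodeboronation and dioxin closure.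

## Compound list

1 | 1,2,4,5-tetrabromobenzene | Brc1cc(Br)c(Br)cc1Br | starting material
2 | (2,4,5-tribromophenyl)lithium | [Li]c1cc(Br)c(Br)cc1Br | intermediate
3 | dimethyl (2,4,5-tribromophenyl)boronate | COB(OC)c1cc(Br)c(Br)cc1Br | intermediate
4 | 2,4,5-tribromophenol | Oc1cc(Br)c(Br)cc1Br | intermediate
5 | 2,4-dibromo-1-iodobenzene | Brc1ccc(I)c(Br)c1 | starting material
6 | 2,4-dibromo-1-(diacetoxyiodo)benzene | CC(=O)OI(OC(C)=O)c1ccc(Br)cc1Br | intermediate
7 | 3,4,6-tribromo-2-[(2,4-dibromophenyl)iodonio]phenolate | [O-]c1c(Br)cc(Br)c(Br)c1[I+]c1ccc(Br)cc1Br | intermediate
8 | 1,2,5-tribromo-4-(2,4-dibromophenoxy)-3-iodobenzene | Ic1c(Br)c(Br)cc(Br)c1Oc1ccc(Br)cc1Br | intermediate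
9 | [2,3,5-tribromo-6-(2,4-dibromophenoxy)phenyl]magnesium chloride | Cl[Mg]c1c(Br)c(Br)cc(Br)c1Oc1ccc(Br)cc1Br | intermediate
10 | dimethyl [2,3,5-tribromo-6-(2,4-dibromophenoxy)phenyl]boronate | COB(OC)c1c(Br)c(Br)cc(Br)c1Oc1ccc(Br)cc1Br | intermediate
11 | 2,3,5-tribromo-6-(2,4-dibromophenoxy)phenol | Oc1c(Br)c(Br)cc(Br)c1Oc1ccc(Br)cc1Br | target

## Step count and least certain steps

Total: 4 steps. Longest linear sequence: 3 steps (1 → 4 → 8 → 11, or 5 → 6 → 8 → 11).

**Step 3 (key step).** The most likely failure is two-electron oxidation of the phenolate by the iodine(III) reagent (dearomatisation with loss of bromide) in place of C–I bond formation. The second is that, once 7 has formed, loss of the aryl iodide or intermolecular aryl transfer competes with the 1,4-shift, because the tribromophenolate oxygen is a weak nucleophile. The fallback separates the two bond formations and uses only established chemistry. It sets out from 4, which is iodinated at its free ortho carbon (N-iodosuccinimide, catalytic acid, MeCN) to 3,4,6-tribromo-2-iodophenol F1. In parallel 6 is condensed with purchased (2,4-dibromophenyl)boronic acid under triflic acid to the symmetric salt bis(2,4-dibromophenyl)iodonium trifluoromethanesulfonate F2. The potassium salt of F1 (t-BuOK, THF) is then arylated by F2 without metal, and the sequence comes back to the route at 8. The cost is two more operations and one ring B unit released as 5, which can be returned to step 2.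

**Step 4.** The risks are loss of magnesium halide from the ortho-bromo arylmagnesium (aryne formation) before it is borylated, and protonation or protodeboronation that returns C–H in place of C–O at the hindered, electron-poor carbon. The fallback avoids an aryl–metal species next to bromine. It sets out from 8, whose C–I bond is etherified with benzyl alcohol under copper catalysis (CuI, a phenanthroline ligand, Cs2CO3, toluene, 80 °C; C–I reacts well before C–Br and no free phenoxide is present that could close a dioxin), giving 1-(benzyloxy)-2,3,5-tribromo-6-(2,4-dibromophenoxy)benzene F3. Debenzylation with BCl3 and pentamethylbenzene at −78 °C, which leaves C–Br bonds alone, comes back to the route at 11.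

**Step 2.** The risk is incomplete oxidation of the electron-poor, ortho-substituted iodoarene, or over-oxidation to iodine(V) if the temperature is raised to force it. The fallback changes the oxidant and the sequence. It sets out from 5, which is chlorinated at iodine to 2,4-dibromo-1-(dichloro-λ3-iodanyl)benzene F4. Aqueous NaOH hydrolyses F4 to 2,4-dibromo-1-iodosylbenzene F5, and dissolving F5 in acetic acid comes back to the route at 6.

## Further compounds

F1 | step 3 | 3,4,6-tribromo-2-iodophenol | Oc1c(I)c(Br)c(Br)cc1Br
F2 | step 3 | bis(2,4-dibromophenyl)iodonium trifluoromethanesulfonate | Brc1ccc([I+]c2ccc(Br)cc2Br)c(Br)c1.[O-]S(=O)(=O)C(F)(F)F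
F3 | step 4 | 1-(benzyloxy)-2,3,5-tribromo-6-(2,4-dibromophenoxy)benzene | Brc1cc(Br)c(Oc2ccc(Br)cc2Br)c(OCc2ccccc2)c1Br
F4 | step 2 | 2,4-dibromo-1-(dichloro-λ3-iodanyl)benzene | ClI(Cl)c1ccc(Br)cc1Br
F5 | step 2 | 2,4-dibromo-1-iodosylbenzene | O=Ic1ccc(Br)cc1Br
A1 | alternative 1 | 3,4,6-tribromo-2-methoxyphenol | COc1c(Br)c(Br)cc(Br)c1O
A2 | alternative 1 | 1,2,5-tribromo-4-(2,4-dibromophenoxy)-3-methoxybenzene | COc1c(Br)c(Br)cc(Br)c1Oc1ccc(Br)cc1Br
A3 | alternative 2 | 2,4-dibromophenol | Oc1ccc(Br)cc1Br
A4 | alternative 2 | 2,3,5-tribromophenol | Oc1cc(Br)cc(Br)c1Br
A5 | alternative 2 | 2,3,5-tribromo-4-(2,4-dibromophenoxy)phenol | Oc1cc(Br)c(Oc2ccc(Br)cc2Br)c(Br)c1Br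
A6 | alternative 3 | 2-phenoxyphenyl acetate | CC(=O)Oc1ccccc1Oc1ccccc1
A7 | alternative 3 | 3,5-dibromo-2-(2,4-dibromophenoxy)phenyl acetate | CC(=O)Oc1cc(Br)cc(Br)c1Oc1ccc(Br)cc1Br
A8 | alternative 3 | 3,5-dibromo-2-(2,4-dibromophenoxy)phenol | Oc1cc(Br)cc(Br)c1Oc1ccc(Br)cc1Br
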